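A direct plan would buy ring A complete (3,5-dimethoxyphenol) and turn it in three steps into the silyl triflate A1. CsF would release 3,5-dimethoxybenzyne from A1, and the aryne would insert into the acyl C–O bond of the arylpropiolic acid A2 (six steps from 2,6-dimethoxyphenol) to give the ynone A3. A 6-endo oxa-Michael closure would give the flavone A4, and BCl3 would end the route. Its weakest steps would be:
(a) the carbamoylation, ortho-silylation and triflation that lead to A1, three steps that add no skeletal atom to a ring bought complete;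
(b) the aryne insertion at 125 °C on both advanced fragments, in which the caesium arylpropiolate could lose CO2, the aryl anion could be protonated or add to the alkyne, and the ynone phenoxide could close in the hot basic medium with no control between 5-exo (aurone) and 6-endo (flavone);
(c) the last step, in which BCl3 would have to tell the 5-OMe from four other methyl ethers, two of them next to the new 3'-O–B bond, on the most precious material.

**Plan of the new route.** After removal of the benzyl group, four bonds of ring A are cut at once (C4a–C5, C5–C6, C7–C8, C8–C8a), which leaves a 6-aryl-4-pyranone bearing a diazoacetyl group, and methoxyethyne. The pyranone is cut to an aryl 1,3-diketone and diethyl oxalate. The rings arise in the order B (bought), C (4-pyranone), A (last). The enabling feature is that ring A is a resorcinol monomethyl ether with H on C6 and C8, its free OH (C5) next to the fusion carbon C4a and its OMe (C7) meta to it, and that its C4a–C8a bond is the C5(H)=C6 enol-ether double bond of a monocyclic 2-aryl-4-pyranone. This is the pattern that a vinylketene and an alkoxyalkyne assemble. No aryne precursor is made, O5 is born as a free hydroxyl and O7 as its methyl ether (no selective ether cleavage), and ring C exists before ring A, so no 5-exo/6-endo choice arises.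

Key step: step 9

Remark: methoxyethyne (bp 23 °C) is assumed not to be reliably purchasable and is therefore made in step 8 and used as a cold solution; compounds 1 and 14 are catalogue compounds.

Step 1
Reactants: 1 1-(2,4,5-trimethoxyphenyl)ethanone
Product: 2 2-methyl-2-(2,4,5-trimethoxyphenyl)-1,3-dioxolane
Conditions: HOCH2CH2OH, p-TsOH (cat.), toluene, reflux, Dean–Stark
Reagents that add atoms: ethylene glycol, OCCO
Why: Acid-catalysed ketalisation with azeotropic removal of water masks the ketone so that the ring can be metalated in the next step.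

Step 2
Reactants: 2 2-methyl-2-(2,4,5-trimethoxyphenyl)-1,3-dioxolane
Product: 6 1-(3-hydroxy-2,4,5-trimethoxyphenyl)ethanone, via aryllithium 3 (not isolated), via dimethyl arylboronate 4 (not isolated), via ketal phenol 5 (not isolated)
Conditions: n-BuLi, TMEDA, THF, 0 °C → rt; B(OMe)3, −78 °C → rt; 30% H2O2, aq. NaOH, 0 °C; then 2 M HCl, rt
Reagents that add atoms: hydrogen peroxide, OO; water, O
Why: Directed ortho-metalation should take place at C3, the only ring position flanked by two methoxy groups (the site at which 1,2,4-trimethoxybenzene is lithiated), whereas C6 has one methoxy neighbour and the bulky, weakly coordinating ketal; borylation, peroxide oxidation of the C–B bond and acid hydrolysis of the ketal then give the hydroxy ketone.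

Step 3
Reactants: 6 1-(3-hydroxy-2,4,5-trimethoxyphenyl)ethanone
Product: 7 1-[3-(benzyloxy)-2,4,5-trimethoxyphenyl]ethanone
Conditions: BnBr, K2CO3, DMF, rt
Reagents that add atoms: benzyl bromide, BrCc1ccccc1
Why: Williamson etherification; the benzyl ether should survive enolate chemistry, acid cyclodehydration, acyl chloride formation and irradiation, and it leaves at the end by neutral hydrogenolysis.

Step 4
Reactants: 7 1-[3-(benzyloxy)-2,4,5-trimethoxyphenyl]ethanone
Product: 8 1-[3-(benzyloxy)-2,4,5-trimethoxyphenyl]butane-1,3-dione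
Conditions: NaH, EtOAc, THF, reflux; aq. HCl
Reagents that add atoms: ethyl acetate, CCOC(C)=O
Why: Crossed Claisen condensation of the ketone enolate with ethyl acetate, driven by formation of the sodium diketonate.

Step 5
Reactants: 8 1-[3-(benzyloxy)-2,4,5-trimethoxyphenyl]butane-1,3-dione
Product: 10 ethyl 6-[3-(benzyloxy)-2,4,5-trimethoxyphenyl]-4-oxo-4H-pyran-2-carboxylate, via triketo ester 9 (not isolated)
Conditions: (CO2Et)2, NaOEt, EtOH, 0 °C → rt; aq. HCl; then p-TsOH (cat.), toluene, 80 °C
Reagents that add atoms: diethyl oxalate, CCOC(=O)C(=O)OCC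
Why: Claisen condensation of the diketone at its terminal methyl group with diethyl oxalate (as in the classical route from benzoylacetone to 6-phenylcomanic ester), followed by acid cyclodehydration of the 1,3,5-tricarbonyl chain, in which the enol oxygen of the aryl ketone adds to the α-keto ester carbonyl and water is lost, closes ring C as the 4-pyranone.

Step 6
Reactants: 10 ethyl 6-[3-(benzyloxy)-2,4,5-trimethoxyphenyl]-4-oxo-4H-pyran-2-carboxylate
Product: 11 6-[3-(benzyloxy)-2,4,5-trimethoxyphenyl]-4-oxo-4H-pyran-2-carboxylic acid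
Conditions: LiOH (1.2 equiv), THF–H2O, 0 °C; then 1 M HCl
Reagents that add atoms: lithium hydroxide, [Li+].[OH-]
Why: Saponification of an activated heteroaryl ester, run cold with a small excess of hydroxide so that the pyranone ring is not opened.

Step 7
Reactants: 11 6-[3-(benzyloxy)-2,4,5-trimethoxyphenyl]-4-oxo-4H-pyran-2-carboxylic acid
Product: 13 2-[3-(benzyloxy)-2,4,5-trimethoxyphenyl]-6-(2-diazoacetyl)-4H-pyran-4-one, via acid chloride 12 (not isolated)
Conditions: (COCl)2, DMF (cat.), CH2Cl2, 0 °C → rt; then TMSCHN2, THF–MeCN, 0 °C → rt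
Reagents that add atoms: trimethylsilyldiazomethane, C[Si](C)(C)C=[N+]=[N-]
Why: Acid chloride formation through the Vilsmeier chloride and C-acylation of the diazoalkane (first stage of an Arndt–Eistert sequence), the C–Si bond being cleaved by the chloride released, as known for chromone-2-carbonyl chlorides.

Step 8
Reactants: 14 2-chloro-1,1-dimethoxyethane
Product: 16 methoxyethyne, via sodium methoxyacetylide 15 (not isolated)
Conditions: NaNH2 (3 equiv), NH3 (l), −33 °C; then satd aq. NaCl, −20 °C; distilled into cold ClCH2CH2Cl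
Reagents that add atoms: none
Why: Twofold base-induced elimination (loss of methanol, then of HCl) gives the alkynyl ether, which is held as its sodium acetylide and set free by the aqueous quench.

Step 9
Reactants: 13 2-[3-(benzyloxy)-2,4,5-trimethoxyphenyl]-6-(2-diazoacetyl)-4H-pyran-4-one; 16 methoxyethyne
Product: 20 2-[3-(benzyloxy)-2,4,5-trimethoxyphenyl]-5-hydroxy-7-methoxy-4H-chromen-4-one, via pyranonylketene 17 (not isolated), via cyclobutenone 18 (not isolated), via dienylketene 19 (not isolated)
Conditions: hν (medium-pressure Hg lamp, Pyrex, flow), 16 (3 equiv), ClCH2CH2Cl, 10 °C; then 80 °C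
Reagents that add atoms: none
Why: Irradiation expels N2 and the pyranonyl group migrates (Wolff rearrangement) to give ketene 17, whose carbonyl carbon is attacked by the nucleophilic CH terminus of the alkynyl ether in a regiospecific [2+2] cycloaddition that closes the four-membered ring of 18 (racemic, transient). 4π-Electrocyclic opening, completed at 80 °C through reversible opening, gives dienylketene 19, and its 6π-electrocyclisation onto the C5–H carbon of the pyranone closes ring A; tautomerisation then gives the phenol. This is the second-generation Danheiser benzannulation (photochemical aromatic annulation of unsaturated and heteroaryl α-diazo ketones with alkoxyalkynes), here with the C5=C6 bond of a 4-pyranone as the vinyl unit. The ketene carbonyl carbon becomes C5–OH, the alkyne carbons become C6–H and C7–OMe and the former diazo carbon becomes C8–H, so the 5-OH/7-OMe pattern follows from connectivity and not from a selective reaction. No stereocentre survives; the step needs the [2+2] regiochemistry, which the polarity of the alkynyl ether secures, and a Wolff rearrangement faster than photoreaction of the pyranone, which light above 300 nm in a thin flow film should secure.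

Step 10
Reactants: 20 2-[3-(benzyloxy)-2,4,5-trimethoxyphenyl]-5-hydroxy-7-methoxy-4H-chromen-4-one
Product: 21 5-hydroxy-2-(3-hydroxy-2,4,5-trimethoxyphenyl)-7-methoxy-4H-chromen-4-one (5,3'-dihydroxy-7,2',4',5'-tetramethoxyflavone)
Conditions: H2 (1 atm), 10% Pd/C, EtOAc–MeOH, rt
Reagents that add atoms: none
Why: Hydrogenolysis of the aryl benzyl ether under neutral conditions, which should leave the hydrogen-bonded 5-hydroxyflavone enone and all methyl ethers untouched at 1 atm and room temperature.

**Compound list**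
1 | 1-(2,4,5-trimethoxyphenyl)ethanone | CC(=O)c1cc(OC)c(OC)cc1OC | starting material
2 | 2-methyl-2-(2,4,5-trimethoxyphenyl)-1,3-dioxolane | CC1(OCCO1)c1cc(OC)c(OC)cc1OC | intermediate
3 | [2,3,6-trimethoxy-5-(2-methyl-1,3-dioxolan-2-yl)phenyl]lithium | [Li]c1c(OC)c(OC)cc(C2(C)OCCO2)c1OC | intermediate
4 | dimethyl [2,3,6-trimethoxy-5-(2-methyl-1,3-dioxolan-2-yl)phenyl]boronate | COB(OC)c1c(OC)c(OC)cc(C2(C)OCCO2)c1OC | intermediate
5 | 2,3,6-trimethoxy-5-(2-methyl-1,3-dioxolan-2-yl)phenol | Oc1c(OC)c(OC)cc(C2(C)OCCO2)c1OC | intermediate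
6 | 1-(3-hydroxy-2,4,5-trimethoxyphenyl)ethanone | CC(=O)c1cc(OC)c(OC)c(O)c1OC | intermediate
7 | 1-[3-(benzyloxy)-2,4,5-trimethoxyphenyl]ethanone | CC(=O)c1cc(OC)c(OC)c(OCc2ccccc2)c1OC | intermediate
8 | 1-[3-(benzyloxy)-2,4,5-trimethoxyphenyl]butane-1,3-dione | CC(=O)CC(=O)c1cc(OC)c(OC)c(OCc2ccccc2)c1OC | intermediate
9 | ethyl 6-[3-(benzyloxy)-2,4,5-trimethoxyphenyl]-2,4,6-trioxohexanoate | CCOC(=O)C(=O)CC(=O)CC(=O)c1cc(OC)c(OC)c(OCc2ccccc2)c1OC | intermediate
10 | ethyl 6-[3-(benzyloxy)-2,4,5-trimethoxyphenyl]-4-oxo-4H-pyran-2-carboxylate | CCOC(=O)c1cc(=O)cc(-c2cc(OC)c(OC)c(OCc3ccccc3)c2OC)o1 | intermediate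
11 | 6-[3-(benzyloxy)-2,4,5-trimethoxyphenyl]-4-oxo-4H-pyran-2-carboxylic acid | OC(=O)c1cc(=O)cc(-c2cc(OC)c(OC)c(OCc3ccccc3)c2OC)o1 | intermediate
12 | 6-[3-(benzyloxy)-2,4,5-trimethoxyphenyl]-4-oxo-4H-pyran-2-carbonyl chloride | O=C(Cl)c1cc(=O)cc(-c2cc(OC)c(OC)c(OCc3ccccc3)c2OC)o1 | intermediate
13 | 2-[3-(benzyloxy)-2,4,5-trimethoxyphenyl]-6-(2-diazoacetyl)-4H-pyran-4-one | [N-]=[N+]=CC(=O)c1cc(=O)cc(-c2cc(OC)c(OC)c(OCc3ccccc3)c2OC)o1 | intermediate
14 | 2-chloro-1,1-dimethoxyethane (chloroacetaldehyde dimethyl acetal) | COC(CCl)OC | starting material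
15 | sodium methoxyacetylide | [Na]C#COC | intermediate
16 | methoxyethyne (methoxyacetylene) | C#COC | intermediate
17 | 2-[3-(benzyloxy)-2,4,5-trimethoxyphenyl]-6-(2-oxoethenyl)-4H-pyran-4-one (pyranonylketene) | O=C=Cc1cc(=O)cc(-c2cc(OC)c(OC)c(OCc3ccccc3)c2OC)o1 | intermediate
18 | 2-[3-(benzyloxy)-2,4,5-trimethoxyphenyl]-6-(2-methoxy-4-oxocyclobut-2-en-1-yl)-4H-pyran-4-one (racemic) | COC1=CC(=O)C1c1cc(=O)cc(-c2cc(OC)c(OC)c(OCc3ccccc3)c2OC)o1 | intermediate
19 | 2-[3-(benzyloxy)-2,4,5-trimethoxyphenyl]-6-[(1E)-2-methoxy-4-oxobuta-1,3-dien-1-yl]-4H-pyran-4-one (dienylketene, pyranonyl cis to the ketene carbon chain) | O=C=C/C(OC)=C\c1cc(=O)cc(-c2cc(OC)c(OC)c(OCc3ccccc3)c2OC)o1 | intermediate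
20 | 2-[3-(benzyloxy)-2,4,5-trimethoxyphenyl]-5-hydroxy-7-methoxy-4H-chromen-4-one | COc1cc(O)c2c(=O)cc(-c3cc(OC)c(OC)c(OCc4ccccc4)c3OC)oc2c1 | intermediate
21 | 5-hydroxy-2-(3-hydroxy-2,4,5-trimethoxyphenyl)-7-methoxy-4H-chromen-4-one | COc1cc(O)c2c(=O)cc(-c3cc(OC)c(OC)c(O)c3OC)oc2c1 | target

**Count.** Total: 10 steps. Longest linear sequence: 9 steps (steps 1–7, 9 and 10); step 8 is a one-step side branch.

**Steps most likely to fail**

1. Step 9. The Wolff rearrangement may stall because the pyranone chromophore and the flavone formed absorb the light. The 4-pyranone may also photoisomerise, the ketene may dimerise before it meets the volatile alkyne, or the sequence may stop at the cyclobutenone. The fallback leaves the benzannulation and builds ring C last by classical chemistry; it sets out from 7 and comes back at 20. Haloform cleavage of 7 (NaOCl, aq. NaOH, dioxane, 0 °C → rt) would give 3-(benzyloxy)-2,4,5-trimethoxybenzoic acid F1. Esterification of one hydroxyl of purchased 1-(2,6-dihydroxy-4-methoxyphenyl)ethanone with F1 (EDC·HCl, DMAP, CH2Cl2) would give 2-acetyl-3-hydroxy-5-methoxyphenyl 3-(benzyloxy)-2,4,5-trimethoxybenzoate F2. Baker–Venkataraman acyl shift (LiN(SiMe3)2, THF, −20 °C → rt) would give 1-[3-(benzyloxy)-2,4,5-trimethoxyphenyl]-3-(2,6-dihydroxy-4-methoxyphenyl)propane-1,3-dione F3. Acid cyclodehydration (p-TsOH, toluene, 80 °C) through either of the two equivalent hydroxyls would give 20.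

2. Step 2. Metalation may go in part to C6, between the ketal and the 5-methoxy group, and the doubly ortho-substituted boronate may lose boron before it is oxidised. The fallback places the oxygen by phenol-directed chemistry instead of lithiation; it sets out from 1 and comes back at 7. BCl3 (CH2Cl2, 0 °C) would cleave only the methyl ether ortho to the carbonyl group and give 1-(2-hydroxy-4,5-dimethoxyphenyl)ethanone F4. IBX (DMF, rt) would oxidise the phenol at its only free ortho position to 3-acetyl-5,6-dimethoxycyclohexa-3,5-diene-1,2-dione F5, which Na2S2O4 in the work-up would reduce to 1-(2,3-dihydroxy-4,5-dimethoxyphenyl)ethanone F6. BnBr (1 equiv) and K2CO3 in DMF would alkylate the hydroxyl that is not hydrogen-bonded to the ketone and give 1-[3-(benzyloxy)-2-hydroxy-4,5-dimethoxyphenyl]ethanone F7. MeI and K2CO3 in refluxing acetone would methylate the chelated hydroxyl to give 7.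

3. Step 7. The chlorinating agent may attack the basic pyranone carbonyl oxygen (chloropyrylium formation), and the diazoalkane may add as a dipole to the electron-poor pyranone double bond. The fallback introduces the diazo group by diazo transfer to a methyl ketone instead of acylation of a diazoalkane; it sets out from 8 and comes back at 13. The dianion of 8 (LiN(i-Pr)2, 2.2 equiv, THF, −78 → 0 °C) would be acylated at its terminal carbon by ethyl 2,2-diethoxypropanoate to give 1-[3-(benzyloxy)-2,4,5-trimethoxyphenyl]-6,6-diethoxyheptane-1,3,5-trione F8. Anhydrous acid (p-TsOH, toluene, 80 °C) would close the pyranone with the ketal still in place, giving 2-[3-(benzyloxy)-2,4,5-trimethoxyphenyl]-6-(1,1-diethoxyethyl)-4H-pyran-4-one F9, and aqueous HCl in THF would then free 2-acetyl-6-[3-(benzyloxy)-2,4,5-trimethoxyphenyl]-4H-pyran-4-one F10. Trifluoroacetylation of its lithium enolate (LiN(SiMe3)2, CF3CO2CH2CF3, THF, −78 °C) would give 1-{6-[3-(benzyloxy)-2,4,5-trimethoxyphenyl]-4-oxo-4H-pyran-2-yl}-4,4,4-trifluorobutane-1,3-dione F11. Detrifluoroacetylative diazo transfer (MsN3, Et3N, H2O, MeCN) would give 13.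

**Further compounds**
F1 | step 9 | 3-(benzyloxy)-2,4,5-trimethoxybenzoic acid | OC(=O)c1cc(OC)c(OC)c(OCc2ccccc2)c1OC
F2 | step 9 | 2-acetyl-3-hydroxy-5-methoxyphenyl 3-(benzyloxy)-2,4,5-trimethoxybenzoate | CC(=O)c1c(O)cc(OC)cc1OC(=O)c1cc(OC)c(OC)c(OCc2ccccc2)c1OC
F3 | step 9 | 1-[3-(benzyloxy)-2,4,5-trimethoxyphenyl]-3-(2,6-dihydroxy-4-methoxyphenyl)propane-1,3-dione | COc1cc(O)c(C(=O)CC(=O)c2cc(OC)c(OC)c(OCc3ccccc3)c2OC)c(O)c1
F4 | step 2 | 1-(2-hydroxy-4,5-dimethoxyphenyl)ethanone | CC(=O)c1cc(OC)c(OC)cc1O
F5 | step 2 | 3-acetyl-5,6-dimethoxycyclohexa-3,5-diene-1,2-dione | CC(=O)C1=CC(OC)=C(OC)C(=O)C1=O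
F6 | step 2 | 1-(2,3-dihydroxy-4,5-dimethoxyphenyl)ethanone | CC(=O)c1cc(OC)c(OC)c(O)c1O
F7 | step 2 | 1-[3-(benzyloxy)-2-hydroxy-4,5-dimethoxyphenyl]ethanone | CC(=O)c1cc(OC)c(OC)c(OCc2ccccc2)c1O
F8 | step 7 | 1-[3-(benzyloxy)-2,4,5-trimethoxyphenyl]-6,6-diethoxyheptane-1,3,5-trione | CCOC(C)(OCC)C(=O)CC(=O)CC(=O)c1cc(OC)c(OC)c(OCc2ccccc2)c1OC
F9 | step 7 | 2-[3-(benzyloxy)-2,4,5-trimethoxyphenyl]-6-(1,1-diethoxyethyl)-4H-pyran-4-one | CCOC(C)(OCC)c1cc(=O)cc(-c2cc(OC)c(OC)c(OCc3ccccc3)c2OC)o1
F10 | step 7 | 2-acetyl-6-[3-(benzyloxy)-2,4,5-trimethoxyphenyl]-4H-pyran-4-one | CC(=O)c1cc(=O)cc(-c2cc(OC)c(OC)c(OCc3ccccc3)c2OC)o1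
F11 | step 7 | 1-{6-[3-(benzyloxy)-2,4,5-trimethoxyphenyl]-4-oxo-4H-pyran-2-yl}-4,4,4-trifluorobutane-1,3-dione | O=C(CC(=O)C(F)(F)F)c1cc(=O)cc(-c2cc(OC)c(OC)c(OCc3ccccc3)c2OC)o1
A1 | direct plan | 3,5-dimethoxy-2-(trimethylsilyl)phenyl trifluoromethanesulfonate | COc1cc(OC)c([Si](C)(C)C)c(OS(=O)(=O)C(F)(F)F)c1
A2 | direct plan | 3-[3-(benzyloxy)-2,4,5-trimethoxyphenyl]prop-2-ynoic acid | OC(=O)C#Cc1cc(OC)c(OC)c(OCc2ccccc2)c1OC
A3 | direct plan | 3-[3-(benzyloxy)-2,4,5-trimethoxyphenyl]-1-(2-hydroxy-4,6-dimethoxyphenyl)prop-2-yn-1-one | COc1cc(O)c(C(=O)C#Cc2cc(OC)c(OC)c(OCc3ccccc3)c2OC)c(OC)c1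
A4 | direct plan | 2-[3-(benzyloxy)-2,4,5-trimethoxyphenyl]-5,7-dimethoxy-4H-chromen-4-one | COc1cc(OC)c2c(=O)cc(-c3cc(OC)c(OC)c(OCc4ccccc4)c3OC)oc2c1
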